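**Retrosynthetic overview**

- The target is a 2-aryl-3-(hydroxymethyl)-4-benzyl oxolane (ring atoms O1, C2, C3, C4, C5; 2,3-trans, 3,4-cis). The strategy rests on reading C3 as a former malonate carbon and the C4 benzyl group as a former arylmethylidene group, so that C3 and C4 can be set late, relayed from C2.
- Key disconnection: the oxolane of the 3,3-diester is cut at O1–C2, C3–C4 and the aryl–CH bond. This gives propargyl alcohol (O1, C5, C4 and the benzylic carbon), an arylidene malonate (C2, C3) and an aryl iodide (the guaiacyl ring).
- The oxolane is the only ring formed. It closes in this three-component palladium coupling, run with a chiral bisphosphine so that C2 is fixed by dynamic kinetic resolution.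
- After the ring: Krapcho loss of one ester (C3, trans to the C2 aryl), hydrogenation of the exocyclic alkene anti to the C3 ester with O-debenzylation (C4), then LiAlH4 reduction.
- Before the ring: Knoevenagel condensation and benzylation of the iodophenol.

Key step: step 3

**Remarks on the chemistry**

- The sense of induction of the bisphosphine in step 3 cannot be predicted. Whichever enantiomer of DTBM-SEGPHOS is shown by experiment to favour the drawn series would be used.
- The spatial arrangement at C2 is the same from compound 9 to the target. The descriptor is R in diester 9 and S from 10 onward only because the CIP ranking of C3 and the aryl carbon is reversed once one ester is gone.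

**Route**

Step 1
Reactants: 1 3,4,5-trimethoxybenzaldehyde; 2 dimethyl malonate
Product: 3 dimethyl 2-(3,4,5-trimethoxybenzylidene)malonate
Conditions: piperidine (0.1 equiv), AcOH (0.1 equiv), toluene, reflux, Dean–Stark trap
Reagents that add atoms: none
Why: Knoevenagel condensation of a non-enolizable aromatic aldehyde with an active methylene compound, driven to completion by azeotropic removal of water.

Step 2
Reactants: 4 4-iodo-2-methoxyphenol
Product: 5 1-(benzyloxy)-4-iodo-2-methoxybenzene
Conditions: BnBr (1.1 equiv), K2CO3 (1.5 equiv), DMF, 50 °C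
Reagents that add atoms: benzyl bromide, BrCc1ccccc1
Why: Williamson ether synthesis on a phenoxide; the benzyl ether masks the acidic phenol, which would otherwise quench the alkoxide and the malonate anion of step 3.

Step 3
Reactants: 6 propargyl alcohol; 3 dimethyl 2-(3,4,5-trimethoxybenzylidene)malonate; 5 1-(benzyloxy)-4-iodo-2-methoxybenzene
Product: 9 dimethyl (2R,4Z)-4-[(4-benzyloxy-3-methoxyphenyl)methylidene]-2-(3,4,5-trimethoxyphenyl)oxolane-3,3-dicarboxylate, via lithium prop-2-yn-1-olate 7 (not isolated), via oxa-Michael adduct lithium enolate 8 (not isolated)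
Conditions: 6 (1.2 equiv), n-BuLi (1.2 equiv), THF, 0 °C; then 3 (1.2 equiv), THF/DMSO, rt; then Pd(dba)2 (5 mol %), DTBM-SEGPHOS (6 mol %, enantiomer chosen for the configuration of 9), 5 (1.0 equiv) added slowly, THF/DMSO, 25 °C
Reagents that add atoms: none
Why: Proposed new method: lithium alkoxide 7 adds reversibly to arylidene malonate 3 (oxa-Michael, O1–C2) to give the racemic malonate enolate 8, whose enantiomers interconvert through 3 and 7; oxidative addition of iodide 5 to the zerovalent palladium–bisphosphine complex gives an aryl complex of divalent palladium that, after loss of iodide in DMSO, binds the alkyne of 8, the malonate carbon attacks the internal alkyne carbon anti to palladium (C3–C4), and reductive elimination from the alkenyl(aryl)palladium forms the aryl–carbon bond and returns zerovalent palladium. The closest known reaction type is the racemic palladium-mediated three-component coupling of propargyl alkoxides, alkylidene malonates and aryl halides to 4-arylidene oxolanes; what is new is the chiral bisphosphine, which is asked to turn the irreversible ring closure into a dynamic kinetic resolution of 8. The oxolane closes in the 5-exo-dig mode. C2, the only new stereocenter, is controlled by the ligand on palladium: the 3,5-di-tert-butyl-4-methoxyphenyl groups on phosphorus reach past the bound alkyne toward the propargylic ether side, so that one enantiomer of 8 can keep its C2 aryl group clear of them in the closure transition state and should cyclize faster, while the other returns to 3 and 7. The step needs retro-addition that is fast relative to ring closure, exclusive exo attack and anti addition: the electron-rich trimethoxyphenyl group and the doubly stabilized malonate carbanion make the oxa-Michael step readily reversible, slow addition of 5 keeps the aryl palladium concentration low, the three-atom tether between C3 and the alkyne allows only the exo closure, and anti attack on the coordinated alkyne places the guaiacyl ring trans to C3, which is the Z alkene.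

Step 4
Reactants: 9 dimethyl (2R,4Z)-4-[(4-benzyloxy-3-methoxyphenyl)methylidene]-2-(3,4,5-trimethoxyphenyl)oxolane-3,3-dicarboxylate
Product: 10 methyl (2S,3S,4Z)-4-[(4-benzyloxy-3-methoxyphenyl)methylidene]-2-(3,4,5-trimethoxyphenyl)oxolane-3-carboxylate
Conditions: LiCl (3 equiv), H2O (2 equiv), DMSO, 140 °C
Reagents that add atoms: none
Why: Krapcho dealkoxycarbonylation, in which chloride demethylates one ester, CO2 is lost and the C3 ester enolate is protonated at its α-carbon (the kinetic site of the dienolate, so the exocyclic alkene should stay in place); under these equilibrating conditions the ester should settle trans to the C2 aryl group (3S), and C2 is safe because it is not enolizable and loss of O1 from the C3 enolate would be a poorly aligned 5-endo elimination.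

Step 5
Reactants: 10 methyl (2S,3S,4Z)-4-[(4-benzyloxy-3-methoxyphenyl)methylidene]-2-(3,4,5-trimethoxyphenyl)oxolane-3-carboxylate
Product: 11 methyl (2S,3S,4R)-4-(4-hydroxy-3-methoxybenzyl)-2-(3,4,5-trimethoxyphenyl)oxolane-3-carboxylate
Conditions: H2 (1 atm), 10% Pd/C, EtOAc, rt
Reagents that add atoms: none
Why: Heterogeneous catalytic hydrogenation should deliver both hydrogens syn to the alkene face opposite the adjacent C3 ester, setting C4 (R) with the benzyl group cis to the ester and trans to the C2 aryl group, while the aryl benzyl ether is cleaved by hydrogenolysis and the cyclic benzylic C2–O1 bond, which reacts much more slowly under neutral conditions at 1 atm, is kept.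

Step 6
Reactants: 11 methyl (2S,3S,4R)-4-(4-hydroxy-3-methoxybenzyl)-2-(3,4,5-trimethoxyphenyl)oxolane-3-carboxylate
Product: 12 [(2S,3R,4R)-4-(4-hydroxy-3-methoxybenzyl)-2-(3,4,5-trimethoxyphenyl)oxolan-3-yl]methanol (the target)
Conditions: LiAlH4 (3 equiv), THF, 0 °C to rt; aqueous Rochelle salt work-up
Reagents that add atoms: none
Why: Hydride reduction of the ester to the primary alcohol, with the phenol carried as its aluminium phenoxide and freed on work-up; reduction at 0 °C should outrun epimerization at C3, so the three stereocenters are kept.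

**Compound list**

1 | 3,4,5-trimethoxybenzaldehyde | COc1cc(C=O)cc(OC)c1OC | starting material
2 | dimethyl malonate | COC(=O)CC(=O)OC | starting material
3 | dimethyl 2-(3,4,5-trimethoxybenzylidene)malonate | COC(=O)C(=Cc1cc(OC)c(OC)c(OC)c1)C(=O)OC | intermediate
4 | 4-iodo-2-methoxyphenol | COc1cc(I)ccc1O | starting material
5 | 1-(benzyloxy)-4-iodo-2-methoxybenzene | COc1cc(I)ccc1OCc1ccccc1 | intermediate
6 | propargyl alcohol (prop-2-yn-1-ol) | C#CCO | starting material
7 | lithium prop-2-yn-1-olate (not isolated) | [Li+].[O-]CC#C | intermediate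
8 | lithium enolate of dimethyl 2-[(prop-2-yn-1-yloxy)(3,4,5-trimethoxyphenyl)methyl]malonate, racemic and equilibrating with 3 and 7 (not isolated) | [Li+].COC(=O)C(=C([O-])OC)C(OCC#C)c1cc(OC)c(OC)c(OC)c1 | intermediate
9 | dimethyl (2R,4Z)-4-[(4-benzyloxy-3-methoxyphenyl)methylidene]-2-(3,4,5-trimethoxyphenyl)oxolane-3,3-dicarboxylate | COc1cc(/C=C2\CO[C@H](c3cc(OC)c(OC)c(OC)c3)C2(C(=O)OC)C(=O)OC)ccc1OCc1ccccc1 | intermediate
10 | methyl (2S,3S,4Z)-4-[(4-benzyloxy-3-methoxyphenyl)methylidene]-2-(3,4,5-trimethoxyphenyl)oxolane-3-carboxylate | COc1cc(/C=C2\CO[C@H](c3cc(OC)c(OC)c(OC)c3)[C@H]2C(=O)OC)ccc1OCc1ccccc1 | intermediate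
11 | methyl (2S,3S,4R)-4-(4-hydroxy-3-methoxybenzyl)-2-(3,4,5-trimethoxyphenyl)oxolane-3-carboxylate | COc1cc(C[C@H]2CO[C@H](c3cc(OC)c(OC)c(OC)c3)[C@H]2C(=O)OC)ccc1O | intermediate
12 | [(2S,3R,4R)-4-(4-hydroxy-3-methoxybenzyl)-2-(3,4,5-trimethoxyphenyl)oxolan-3-yl]methanol | COc1cc(C[C@H]2CO[C@H](c3cc(OC)c(OC)c(OC)c3)[C@H]2CO)ccc1O | target

**Step count**

Total: 6 steps. Longest linear sequence: 5 steps (steps 1, 3, 4, 5, 6).

**Steps most likely to fail**

1. Step 3 (the proposed new method). Ring closure may outrun the retro-oxa-Michael equilibration of 8, so that both enantiomers cyclize. The ligand, bound on the alkyne face remote from C2, may also discriminate poorly, and a bidentate phosphine may slow the closure enough for direct alkynylation of the iodide to compete. Fallback, setting out from 3 (with 5 and 6) and returning at 9: the known racemic coupling is run with an achiral catalyst. The lithium alkoxide from 6 and n-BuLi in THF is treated with 3, then with 5 and PdCl2(PPh3)2 (5 mol %) reduced in the flask by n-BuLi (10 mol %) in THF/DMSO at room temperature. This should give racemic dimethyl (4Z)-4-[(4-benzyloxy-3-methoxyphenyl)methylidene]-2-(3,4,5-trimethoxyphenyl)oxolane-3,3-dicarboxylate F1. Preparative chromatography on a chiral stationary phase (amylose tris(3,5-dimethylphenylcarbamate), supercritical CO2/MeOH) then separates 9 from its enantiomer, dimethyl (2S,4Z)-4-[(4-benzyloxy-3-methoxyphenyl)methylidene]-2-(3,4,5-trimethoxyphenyl)oxolane-3,3-dicarboxylate F2, which is set aside.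

2. Step 4. At 140 °C the dienolate may take its proton at the γ-carbon, moving the alkene into conjugation with the ester. That would erase C3 and the exocyclic alkene needed in step 5. Equilibration at C3 may also stop short of the trans ester. Fallback, setting out from 9 and returning at 10: one ester is saponified with LiOH (1.2 equiv) in THF/MeOH/H2O at 40 °C, where the quaternary C3 cannot enolize. Acidification gives the half-acid (2R,4Z)-4-[(4-benzyloxy-3-methoxyphenyl)methylidene]-3-(methoxycarbonyl)-2-(3,4,5-trimethoxyphenyl)oxolane-3-carboxylic acid F3 (either C3 epimer serves). Heating F3 in toluene at reflux should expel CO2 through the cyclic transition state and give the ester enol, which ketonizes under neutral conditions to 10 mixed with its C3 epimer, methyl (2S,3R,4Z)-4-[(4-benzyloxy-3-methoxyphenyl)methylidene]-2-(3,4,5-trimethoxyphenyl)oxolane-3-carboxylate F4. Brief treatment of the mixture with DBU (0.2 equiv) in CH2Cl2 at room temperature should then equilibrate C3 to the trans ester 10.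

3. Step 5. Facial bias may be insufficient, because the C2 aryl group sits on the face from which hydrogen must come and competes with the C3 ester on the other face. Alkene migration on the catalyst before reduction and slow hydrogenolysis of the benzylic C2–O1 bond are further risks. Fallback, setting out from 10 and returning at 12: the ester is reduced first (LiAlH4, THF, 0 °C) to the homoallylic alcohol [(2S,3R,4Z)-4-[(4-benzyloxy-3-methoxyphenyl)methylidene]-2-(3,4,5-trimethoxyphenyl)oxolan-3-yl]methanol F5. Silylation (TBDPSCl, imidazole, DMF) gives tert-butyl{[(2S,3R,4Z)-4-[(4-benzyloxy-3-methoxyphenyl)methylidene]-2-(3,4,5-trimethoxyphenyl)oxolan-3-yl]methoxy}diphenylsilane F6. Hydrogenation (H2, 1 atm, 10% Pd/C, EtOAc) then meets a much larger group on the C3 face, should add anti to it and removes the benzyl ether, giving 4-{[(3R,4R,5S)-4-{[tert-butyl(diphenyl)silyl]oxymethyl}-5-(3,4,5-trimethoxyphenyl)oxolan-3-yl]methyl}-2-methoxyphenol F7. TBAF in THF removes the silyl group and gives 12.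

**Further compounds**

F1 | step 3 | racemic dimethyl (4Z)-4-[(4-benzyloxy-3-methoxyphenyl)methylidene]-2-(3,4,5-trimethoxyphenyl)oxolane-3,3-dicarboxylate | COc1cc(/C=C2\COC(c3cc(OC)c(OC)c(OC)c3)C2(C(=O)OC)C(=O)OC)ccc1OCc1ccccc1
F2 | step 3 | dimethyl (2S,4Z)-4-[(4-benzyloxy-3-methoxyphenyl)methylidene]-2-(3,4,5-trimethoxyphenyl)oxolane-3,3-dicarboxylate | COc1cc(/C=C2\CO[C@@H](c3cc(OC)c(OC)c(OC)c3)C2(C(=O)OC)C(=O)OC)ccc1OCc1ccccc1
F3 | step 4 | (2R,4Z)-4-[(4-benzyloxy-3-methoxyphenyl)methylidene]-3-(methoxycarbonyl)-2-(3,4,5-trimethoxyphenyl)oxolane-3-carboxylic acid | COc1cc(/C=C2\CO[C@H](c3cc(OC)c(OC)c(OC)c3)C2(C(=O)O)C(=O)OC)ccc1OCc1ccccc1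
F4 | step 4 | methyl (2S,3R,4Z)-4-[(4-benzyloxy-3-methoxyphenyl)methylidene]-2-(3,4,5-trimethoxyphenyl)oxolane-3-carboxylate | COc1cc(/C=C2\CO[C@H](c3cc(OC)c(OC)c(OC)c3)[C@@H]2C(=O)OC)ccc1OCc1ccccc1
F5 | step 5 | [(2S,3R,4Z)-4-[(4-benzyloxy-3-methoxyphenyl)methylidene]-2-(3,4,5-trimethoxyphenyl)oxolan-3-yl]methanol | COc1cc(/C=C2\CO[C@H](c3cc(OC)c(OC)c(OC)c3)[C@H]2CO)ccc1OCc1ccccc1
F6 | step 5 | tert-butyl{[(2S,3R,4Z)-4-[(4-benzyloxy-3-methoxyphenyl)methylidene]-2-(3,4,5-trimethoxyphenyl)oxolan-3-yl]methoxy}diphenylsilane | COc1cc(/C=C2\CO[C@H](c3cc(OC)c(OC)c(OC)c3)[C@H]2CO[Si](c4ccccc4)(c5ccccc5)C(C)(C)C)ccc1OCc1ccccc1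
F7 | step 5 | 4-{[(3R,4R,5S)-4-{[tert-butyl(diphenyl)silyl]oxymethyl}-5-(3,4,5-trimethoxyphenyl)oxolan-3-yl]methyl}-2-methoxyphenol | COc1cc(C[C@H]2CO[C@H](c3cc(OC)c(OC)c(OC)c3)[C@H]2CO[Si](c4ccccc4)(c5ccccc5)C(C)(C)C)ccc1O
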